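**Retrosynthetic overview**

1. Target 35 comes from ring A phenol 29 by functional-group work only: O-methylation at C2, oxidation of the PMB-oxymethyl carbon on C1 to CO2H, then fluoride and dilute acid to free the two hydroxyls and the ring B aldehyde.
2. Ring A, the only ring formed, is disconnected to diazo enone 11 and aryl alkynyl ether 24 by a Wolff rearrangement, [2+2] cycloaddition, four-electron opening and six-electron closure. This makes C4–C5, C1–C2, C5–C6 and C2–C3, and ring B arrives intact on the alkyne oxygen.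
3. Feature used: ring A carries oxygen on C2 and C6 with the carbon-substituted C1 between them (ketene carbonyl oxygen plus ynol ether oxygen), and its C3 side chain, (S)-CH(OH)–CH2–CH(CH3)2, is the skeleton of (S)-leucic acid.
4. Diazo enone 11 comes from L-leucine 1: retentive diazotization, ester, TBS ether, aldehyde, E-selective Wittig reaction with ylide 8, diazo transfer.
5. Alkyne 24 comes from creosol 12: ortho-formylation, demethylation, selective 3-O-SEM ether, dichlorovinyl ether from trichloroethylene 17, dioxolane, aryloxyacetylide plus formaldehyde, PMB ether.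

Key step: step 14

Remark: ring A is numbered C1 (CO2H carbon), C2 (OMe), C3 (side chain), C4, C5, C6 (O-aryl). TBS = tert-butyldimethylsilyl, SEM = 2-(trimethylsilyl)ethoxymethyl, PMB = 4-methoxybenzyl, ArB = 2-(1,3-dioxolan-2-yl)-4-methyl-6-(SEM-oxy)phenyl (protected ring B).

**Route**

Step 1
Reactants: 1 L-leucine
Product: 4 (S)-2-hydroxy-4-methylpentanoic acid, via diazonium carboxylate 2 (not isolated), via α-lactone 3 (not isolated)
Conditions: NaNO2, 1 M H2SO4, H2O, 0 °C → rt
Reagents that add atoms: water, O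
Why: Diazotization gives the diazonium carboxylate, the neighbouring carboxylate displaces N2 with inversion to the α-lactone and water opens it with a second inversion, so the C–O stereocentre is set as (S) with overall retention.

Step 2
Reactants: 4 (S)-2-hydroxy-4-methylpentanoic acid
Product: 5 methyl (S)-2-hydroxy-4-methylpentanoate
Conditions: MeOH, H2SO4 (cat.), reflux
Reagents that add atoms: methanol, CO
Why: Fischer esterification in excess methanol leaves the secondary carbinol stereocentre untouched.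

Step 3
Reactants: 5 methyl (S)-2-hydroxy-4-methylpentanoate
Product: 6 methyl (S)-2-(TBS-oxy)-4-methylpentanoate
Conditions: TBSCl, imidazole, DMF, rt
Reagents that add atoms: tert-butyldimethylsilyl chloride, CC(C)(C)[Si](C)(C)Cl
Why: Imidazole-promoted silylation of a secondary alcohol is routine and gives an ether that survives hydride, ylide, amide base, light and heat.

Step 4
Reactants: 6 methyl (S)-2-(TBS-oxy)-4-methylpentanoate
Product: 7 (S)-2-(TBS-oxy)-4-methylpentanal
Conditions: i-Bu2AlH (1.05 equiv), CH2Cl2, −78 °C; MeOH, then aq KNa tartrate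
Reagents that add atoms: none
Why: The aluminium hemiacetal of an α-silyloxy ester is stable at −78 °C, so the partial reduction stops at the aldehyde, which is used at once to avoid α-epimerization.

Step 5
Reactants: 7 (S)-2-(TBS-oxy)-4-methylpentanal; 8 1-(triphenylphosphoranylidene)propan-2-one
Product: 9 (S,E)-5-(TBS-oxy)-7-methyloct-3-en-2-one
Conditions: CH2Cl2, rt → 40 °C
Reagents that add atoms: none
Why: The Wittig reaction of a stabilized acyl ylide is E-selective and too weakly basic to epimerize the α-silyloxy aldehyde.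

Step 6
Reactants: 9 (S,E)-5-(TBS-oxy)-7-methyloct-3-en-2-one
Product: 11 (S,E)-5-(TBS-oxy)-1-diazo-7-methyloct-3-en-2-one, via trifluoroacetyl diketone 10 (not isolated)
Conditions: LiN(SiMe3)2, THF, −78 °C; CF3CO2CH2CF3; aq HCl work-up; then MsN3, Et3N, H2O, MeCN, rt
Reagents that add atoms: methanesulfonyl azide, CS(=O)(=O)N=[N+]=[N-]; 2,2,2-trifluoroethyl trifluoroacetate, O=C(OCC(F)(F)F)C(F)(F)F (its trifluoroacetyl group stays only in 10)
Why: Detrifluoroacetylative diazo transfer: kinetic enolization at the methyl group, Claisen trifluoroacetylation and sulfonyl azide transfer with loss of the trifluoroacetyl group give the diazo ketone without touching the γ-stereocentre or the E-alkene.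

Step 7
Reactants: 12 2-methoxy-4-methylphenol (creosol)
Product: 14 2-hydroxy-3-methoxy-5-methylbenzaldehyde, via hydroxymethylphenol 13 (not isolated)
Conditions: MgCl2, Et3N, (CH2O)n, MeCN, reflux
Reagents that add atoms: formaldehyde (as paraformaldehyde), C=O
Why: Magnesium phenoxide-directed ortho-formylation (Casnati–Skattebøl) can only occur at the single free ortho position, and the hydroxymethyl intermediate is oxidized by hydride transfer to a second formaldehyde.

Step 8
Reactants: 14 2-hydroxy-3-methoxy-5-methylbenzaldehyde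
Product: 15 2,3-dihydroxy-5-methylbenzaldehyde
Conditions: BBr3, CH2Cl2, −78 → 0 °C; H2O
Reagents that add atoms: none
Why: BBr3 cleaves the aryl methyl ether by bromide attack on the boron-activated O-methyl group, and the non-enolizable aldehyde is recovered on hydrolysis.

Step 9
Reactants: 15 2,3-dihydroxy-5-methylbenzaldehyde
Product: 16 2-hydroxy-5-methyl-3-(SEM-oxy)benzaldehyde
Conditions: NaH (2.2 equiv), DMF, 0 °C; SEMCl (1.0 equiv), 0 °C → rt; aq NH4Cl
Reagents that add atoms: 2-(trimethylsilyl)ethoxymethyl chloride, C[Si](C)(C)CCOCCl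
Why: In the dianion the 2-phenoxide is delocalized into and chelated by the ortho-formyl group, so the more nucleophilic 3-phenoxide takes the single equivalent of chloromethyl ether (Williamson-type alkylation).

Step 10
Reactants: 16 2-hydroxy-5-methyl-3-(SEM-oxy)benzaldehyde; 17 trichloroethylene
Product: 19 2-[(E)-1,2-dichloroethenyloxy]-5-methyl-3-(SEM-oxy)benzaldehyde, via dichloroacetylene 18 (not isolated)
Conditions: K2CO3, DMF, 70 °C
Reagents that add atoms: none
Why: Carbonate dehydrochlorinates trichloroethylene to dichloroacetylene, to which the phenoxide adds in anti fashion to give the (E)-dichlorovinyl ether after protonation, the standard entry to aryl alkynyl ethers.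

Step 11
Reactants: 19 2-[(E)-1,2-dichloroethenyloxy]-5-methyl-3-(SEM-oxy)benzaldehyde
Product: 20 2-{2-[(E)-1,2-dichloroethenyloxy]-5-methyl-3-(SEM-oxy)phenyl}-1,3-dioxolane
Conditions: Me3SiOCH2CH2OSiMe3, Me3SiOTf (cat.), CH2Cl2, −78 → −20 °C; pyridine
Reagents that add atoms: 1,2-bis(trimethylsilyloxy)ethane, C[Si](C)(C)OCCO[Si](C)(C)C
Why: Noyori acetalization is aprotic, cold and driven by Si–O–Si bond formation, so the SEM acetal and the electron-poor dichlorovinyl ether survive while the aldehyde is masked against butyllithium.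

Step 12
Reactants: 20 2-{2-[(E)-1,2-dichloroethenyloxy]-5-methyl-3-(SEM-oxy)phenyl}-1,3-dioxolane
Product: 23 3-[2-(1,3-dioxolan-2-yl)-4-methyl-6-(SEM-oxy)phenoxy]prop-2-yn-1-ol, via chloroalkyne 21 (not isolated), via lithium aryloxyacetylide 22 (not isolated)
Conditions: n-BuLi (2.5 equiv), THF, −78 → −40 °C; (CH2O)n, −40 °C → rt; aq NH4Cl (pH 7–8)
Reagents that add atoms: formaldehyde (as paraformaldehyde), C=O; n-butyllithium, [Li]CCCC (lithium stays only in 22)
Why: Butyllithium effects dehydrochlorination to the chloroalkyne and chlorine–lithium exchange to the aryloxyacetylide, which adds to formaldehyde as an ordinary acetylide, while the low temperature keeps ortho-lithiation next to the SEM-oxy group from competing.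

Step 13
Reactants: 23 3-[2-(1,3-dioxolan-2-yl)-4-methyl-6-(SEM-oxy)phenoxy]prop-2-yn-1-ol
Product: 24 2-[2-({3-[(4-methoxybenzyl)oxy]prop-1-yn-1-yl}oxy)-5-methyl-3-(SEM-oxy)phenyl]-1,3-dioxolane
Conditions: NaH, PMBCl, Bu4NI (cat.), THF/DMF, 0 °C → rt
Reagents that add atoms: 4-methoxybenzyl chloride, COc1ccc(CCl)cc1
Why: Williamson etherification under basic conditions is compatible with the acid-sensitive ynol ether and both acetals.

Step 14
Reactants: 11 (S,E)-5-(TBS-oxy)-1-diazo-7-methyloct-3-en-2-one; 24 2-[2-({3-[(4-methoxybenzyl)oxy]prop-1-yn-1-yl}oxy)-5-methyl-3-(SEM-oxy)phenyl]-1,3-dioxolane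
Product: 29 3-(ArB-oxy)-2-[(PMB-oxy)methyl]-6-[(S)-1-(TBS-oxy)-3-methylbutyl]phenol, via vinylketene 25 (not isolated), via cyclobutenone 26 (not isolated), via dienylketene 27 (not isolated), via cyclohexadienone 28 (not isolated)
Conditions: hν (300–350 nm, Pyrex), degassed ClCH2CH2Cl, rt, 11 (1.3 equiv) added in portions to 24; then 80 °C; K2CO3, MeOH, rt (work-up, cleaves any aryl ester from O-acylation of the phenol)
Reagents that add atoms: none
Why: Light-induced loss of N2 and Wolff shift of the alkenyl group of 11 (C4–C5) give vinylketene 25, whose carbonyl carbon bonds to the nucleophilic alkyne carbon of 24 remote from oxygen while its α-carbon bonds to the oxygen-bearing alkyne carbon in a [2+2] cycloaddition (C1–C2 and C5–C6) to cyclobutenone 26. Heating opens 26 by four-electron electrocyclic cleavage to dienylketene 27, which closes ring A by six-electron electrocyclization (C2–C3, six-membered carbocycle) to dienone 28 and tautomerizes to phenol 29. The closest known reaction is the photochemical Danheiser benzannulation of unsaturated α-diazo ketones with alkoxy- and siloxyalkynes, applied here to an aryl alkynyl ether. No stereocentre is formed, the allylic C–O stereocentre is not enolizable in any intermediate, and the E-alkene keeps its hydrogen out of reach of a 1,5-shift to the ketene. The only selectivity needed is the regiochemistry of the [2+2] step, secured by the polarization of the ynol ether, which places the aryloxy group meta (C6) and the PMB-oxymethyl carbon ortho (C1) to the new hydroxyl (C2).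

Step 15
Reactants: 29 3-(ArB-oxy)-2-[(PMB-oxy)methyl]-6-[(S)-1-(TBS-oxy)-3-methylbutyl]phenol
Product: 30 ArB 3-methoxy-2-[(PMB-oxy)methyl]-4-[(S)-1-(TBS-oxy)-3-methylbutyl]phenyl ether
Conditions: MeI, Cs2CO3, DMF, rt → 40 °C
Reagents that add atoms: iodomethane, CI
Why: Williamson methylation of the caesium phenoxide with the smallest electrophile overcomes the two ortho substituents and installs the C2 methoxy group.

Step 16
Reactants: 30 ArB 3-methoxy-2-[(PMB-oxy)methyl]-4-[(S)-1-(TBS-oxy)-3-methylbutyl]phenyl ether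
Product: 31 {6-(ArB-oxy)-2-methoxy-3-[(S)-1-(TBS-oxy)-3-methylbutyl]phenyl}methanol
Conditions: DDQ, CH2Cl2/pH 7 buffer, 0 °C → rt
Reagents that add atoms: none
Why: DDQ abstracts hydride from the unhindered 4-methoxybenzylic position and water hydrolyses the oxocarbenium ion, while the buffered medium protects the dioxolane, SEM and silyl ethers.

Step 17
Reactants: 31 {6-(ArB-oxy)-2-methoxy-3-[(S)-1-(TBS-oxy)-3-methylbutyl]phenyl}methanol
Product: 32 6-(ArB-oxy)-2-methoxy-3-[(S)-1-(TBS-oxy)-3-methylbutyl]benzaldehyde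
Conditions: Dess–Martin periodinane, NaHCO3, CH2Cl2, rt
Reagents that add atoms: none
Why: Buffered Dess–Martin oxidation converts the primary benzylic alcohol to the aldehyde without over-oxidation, and no free phenol or other alcohol is present.

Step 18
Reactants: 32 6-(ArB-oxy)-2-methoxy-3-[(S)-1-(TBS-oxy)-3-methylbutyl]benzaldehyde
Product: 33 6-(ArB-oxy)-2-methoxy-3-[(S)-1-(TBS-oxy)-3-methylbutyl]benzoic acid
Conditions: NaClO2, NaH2PO4, 2-methyl-2-butene, t-BuOH/H2O, rt
Reagents that add atoms: sodium chlorite, [Na+].[O-]Cl=O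
Why: Pinnick oxidation takes the hindered non-enolizable aldehyde to the acid at about pH 4, too mild to hydrolyse the dioxolane, and the alkene scavenger keeps hypochlorous acid off the electron-rich rings.

Step 19
Reactants: 33 6-(ArB-oxy)-2-methoxy-3-[(S)-1-(TBS-oxy)-3-methylbutyl]benzoic acid
Product: 34 6-[2-(1,3-dioxolan-2-yl)-6-hydroxy-4-methylphenoxy]-3-[(S)-1-hydroxy-3-methylbutyl]-2-methoxybenzoic acid
Conditions: Bu4NF (excess), THF/DMPU, rt → 60 °C; aq NH4Cl
Reagents that add atoms: none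
Why: Fluoride cleaves the Si–O bond of the TBS ether and attacks silicon of the SEM group, which fragments to ethylene, formaldehyde and the phenoxide, while the dioxolane, methyl ether and diaryl ether are inert to fluoride.

Step 20
Reactants: 34 6-[2-(1,3-dioxolan-2-yl)-6-hydroxy-4-methylphenoxy]-3-[(S)-1-hydroxy-3-methylbutyl]-2-methoxybenzoic acid
Product: 35 tenellic acid B, 6-(2-formyl-6-hydroxy-4-methylphenoxy)-3-[(S)-1-hydroxy-3-methylbutyl]-2-methoxybenzoic acid
Conditions: 0.5 M aq HCl, THF, 0 °C → rt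
Reagents that add atoms: water, O
Why: Acid-catalysed hydrolysis of the aryl dioxolane proceeds through its oxocarbenium ion, whereas the benzylic alcohol on the carboxyl-bearing ring A should ionize far more slowly in cold dilute aqueous acid, so the (S) centre is kept.

**Compound list**

1 | L-leucine | CC(C)C[C@H](N)C(=O)O | starting material
2 | (S)-1-carboxylato-3-methylbutane-1-diazonium | CC(C)C[C@H]([N+]#N)C(=O)[O-] | intermediate (not isolated)
3 | (R)-3-(2-methylpropyl)oxiran-2-one | CC(C)C[C@@H]1C(=O)O1 | intermediate (not isolated)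
4 | (S)-2-hydroxy-4-methylpentanoic acid | CC(C)C[C@H](O)C(=O)O | intermediate
5 | methyl (S)-2-hydroxy-4-methylpentanoate | CC(C)C[C@H](O)C(=O)OC | intermediate
6 | methyl (S)-2-(tert-butyldimethylsilyloxy)-4-methylpentanoate | CC(C)C[C@H](O[Si](C)(C)C(C)(C)C)C(=O)OC | intermediate
7 | (S)-2-(tert-butyldimethylsilyloxy)-4-methylpentanal | CC(C)C[C@H](O[Si](C)(C)C(C)(C)C)C=O | intermediate
8 | 1-(triphenylphosphoranylidene)propan-2-one | CC(=O)C=P(c1ccccc1)(c1ccccc1)c1ccccc1 | starting material
9 | (S,E)-5-(tert-butyldimethylsilyloxy)-7-methyloct-3-en-2-one | CC(=O)/C=C/[C@@H](O[Si](C)(C)C(C)(C)C)CC(C)C | intermediate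
10 | (S,E)-7-(tert-butyldimethylsilyloxy)-1,1,1-trifluoro-9-methyldec-5-ene-2,4-dione | O=C(CC(=O)/C=C/[C@@H](O[Si](C)(C)C(C)(C)C)CC(C)C)C(F)(F)F | intermediate (not isolated)
11 | (S,E)-5-(tert-butyldimethylsilyloxy)-1-diazo-7-methyloct-3-en-2-one | [N-]=[N+]=CC(=O)/C=C/[C@@H](O[Si](C)(C)C(C)(C)C)CC(C)C | intermediate (key-step precursor)
12 | 2-methoxy-4-methylphenol (creosol) | COc1cc(C)ccc1O | starting material
13 | 2-(hydroxymethyl)-6-methoxy-4-methylphenol | COc1cc(C)cc(CO)c1O | intermediate (not isolated)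
14 | 2-hydroxy-3-methoxy-5-methylbenzaldehyde | COc1cc(C)cc(C=O)c1O | intermediate
15 | 2,3-dihydroxy-5-methylbenzaldehyde | Cc1cc(O)c(O)c(C=O)c1 | intermediate
16 | 2-hydroxy-5-methyl-3-{[2-(trimethylsilyl)ethoxy]methoxy}benzaldehyde | Cc1cc(OCOCC[Si](C)(C)C)c(O)c(C=O)c1 | intermediate
17 | trichloroethylene | ClC=C(Cl)Cl | starting material
18 | dichloroacetylene | ClC#CCl | intermediate (not isolated)
19 | 2-[(E)-1,2-dichloroethenyloxy]-5-methyl-3-{[2-(trimethylsilyl)ethoxy]methoxy}benzaldehyde | Cc1cc(OCOCC[Si](C)(C)C)c(O/C(Cl)=C\Cl)c(C=O)c1 | intermediate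
20 | 2-{2-[(E)-1,2-dichloroethenyloxy]-5-methyl-3-{[2-(trimethylsilyl)ethoxy]methoxy}phenyl}-1,3-dioxolane | Cc1cc(OCOCC[Si](C)(C)C)c(O/C(Cl)=C\Cl)c(C2OCCO2)c1 | intermediate
21 | 2-{2-(chloroethynyloxy)-5-methyl-3-{[2-(trimethylsilyl)ethoxy]methoxy}phenyl}-1,3-dioxolane | Cc1cc(OCOCC[Si](C)(C)C)c(OC#CCl)c(C2OCCO2)c1 | intermediate (not isolated)
22 | {[2-(1,3-dioxolan-2-yl)-4-methyl-6-{[2-(trimethylsilyl)ethoxy]methoxy}phenoxy]ethynyl}lithium | Cc1cc(OCOCC[Si](C)(C)C)c(OC#C[Li])c(C2OCCO2)c1 | intermediate (not isolated)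
23 | 3-[2-(1,3-dioxolan-2-yl)-4-methyl-6-{[2-(trimethylsilyl)ethoxy]methoxy}phenoxy]prop-2-yn-1-ol | Cc1cc(OCOCC[Si](C)(C)C)c(OC#CCO)c(C2OCCO2)c1 | intermediate
24 | 2-[2-({3-[(4-methoxybenzyl)oxy]prop-1-yn-1-yl}oxy)-5-methyl-3-{[2-(trimethylsilyl)ethoxy]methoxy}phenyl]-1,3-dioxolane | COc1ccc(COCC#COc2c(OCOCC[Si](C)(C)C)cc(C)cc2C3OCCO3)cc1 | intermediate (key-step precursor)
25 | (S,E)-5-(tert-butyldimethylsilyloxy)-7-methylocta-1,3-dien-1-one (vinylketene) | O=C=C/C=C/[C@@H](O[Si](C)(C)C(C)(C)C)CC(C)C | intermediate (not isolated)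
26 | 3-(ArB-oxy)-2-[(4-methoxybenzyloxy)methyl]-4-[(S,E)-3-(tert-butyldimethylsilyloxy)-5-methylhex-1-en-1-yl]cyclobut-2-en-1-one (C4 epimers) | O=C1C(COCc2ccc(OC)cc2)=C(Oc3c(OCOCC[Si](C)(C)C)cc(C)cc3C4OCCO4)C1/C=C/[C@@H](O[Si](C)(C)C(C)(C)C)CC(C)C | intermediate (not isolated)
27 | (S)-3-(ArB-oxy)-2-[(4-methoxybenzyloxy)methyl]-7-(tert-butyldimethylsilyloxy)-9-methyldeca-1,3,5-trien-1-one, C2 and C5 cis on C3=C4, 5E (dienylketene) | O=C=C(COCc1ccc(OC)cc1)/C(Oc2c(OCOCC[Si](C)(C)C)cc(C)cc2C3OCCO3)=C\C=C\[C@@H](O[Si](C)(C)C(C)(C)C)CC(C)C | intermediate (not isolated)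
28 | 3-(ArB-oxy)-2-[(4-methoxybenzyloxy)methyl]-6-[(S)-1-(tert-butyldimethylsilyloxy)-3-methylbutyl]cyclohexa-2,4-dien-1-one (C6 epimers) | O=C1C(COCc2ccc(OC)cc2)=C(Oc3c(OCOCC[Si](C)(C)C)cc(C)cc3C4OCCO4)C=CC1[C@@H](O[Si](C)(C)C(C)(C)C)CC(C)C | intermediate (not isolated)
29 | 3-(ArB-oxy)-2-[(4-methoxybenzyloxy)methyl]-6-[(S)-1-(tert-butyldimethylsilyloxy)-3-methylbutyl]phenol | Oc1c([C@@H](O[Si](C)(C)C(C)(C)C)CC(C)C)ccc(Oc2c(OCOCC[Si](C)(C)C)cc(C)cc2C3OCCO3)c1COCc1ccc(OC)cc1 | intermediate (key-step product)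
30 | ArB 3-methoxy-2-[(4-methoxybenzyloxy)methyl]-4-[(S)-1-(tert-butyldimethylsilyloxy)-3-methylbutyl]phenyl ether | COc1c([C@@H](O[Si](C)(C)C(C)(C)C)CC(C)C)ccc(Oc2c(OCOCC[Si](C)(C)C)cc(C)cc2C3OCCO3)c1COCc1ccc(OC)cc1 | intermediate
31 | {6-(ArB-oxy)-2-methoxy-3-[(S)-1-(tert-butyldimethylsilyloxy)-3-methylbutyl]phenyl}methanol | COc1c([C@@H](O[Si](C)(C)C(C)(C)C)CC(C)C)ccc(Oc2c(OCOCC[Si](C)(C)C)cc(C)cc2C3OCCO3)c1CO | intermediate
32 | 6-(ArB-oxy)-2-methoxy-3-[(S)-1-(tert-butyldimethylsilyloxy)-3-methylbutyl]benzaldehyde | COc1c([C@@H](O[Si](C)(C)C(C)(C)C)CC(C)C)ccc(Oc2c(OCOCC[Si](C)(C)C)cc(C)cc2C3OCCO3)c1C=O | intermediate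
33 | 6-(ArB-oxy)-2-methoxy-3-[(S)-1-(tert-butyldimethylsilyloxy)-3-methylbutyl]benzoic acid | COc1c([C@@H](O[Si](C)(C)C(C)(C)C)CC(C)C)ccc(Oc2c(OCOCC[Si](C)(C)C)cc(C)cc2C3OCCO3)c1C(=O)O | intermediate
34 | 6-[2-(1,3-dioxolan-2-yl)-6-hydroxy-4-methylphenoxy]-3-[(S)-1-hydroxy-3-methylbutyl]-2-methoxybenzoic acid | COc1c([C@@H](O)CC(C)C)ccc(Oc2c(O)cc(C)cc2C3OCCO3)c1C(=O)O | intermediate
35 | tenellic acid B, 6-(2-formyl-6-hydroxy-4-methylphenoxy)-3-[(S)-1-hydroxy-3-methylbutyl]-2-methoxybenzoic acid | COc1c([C@@H](O)CC(C)C)ccc(Oc2c(O)cc(C)cc2C=O)c1C(=O)O | target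

**Step count and risks**

Total step count: 20 (steps 1–6 to diazo enone 11, steps 7–13 to alkyne 24, steps 14–20 in common).
Longest linear sequence: 14 steps (creosol 12 to 35, steps 7–20).

Steps most likely to fail:

1. Step 14. The [2+2] capture of vinylketene 25 by the di-ortho-substituted, weakly donating aryloxyalkyne may be slower than ketene dimerization and O-acylation of the product phenol, and the enone alkene may photoisomerize before the Wolff shift. The fallback sets out from 11 and comes back at 30: ring B is taken off the alkyne and the benzannulation is run with a siloxyalkyne, the established partner.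
   - 4-Methoxybenzyl propargyl ether F1 (propargyl alcohol, NaH, PMBCl) is converted through its lithium acetylide into triisopropyl({3-[(4-methoxybenzyl)oxy]prop-1-yn-1-yl}oxy)silane F2 (n-BuLi, THF, −78 °C; LiOOt-Bu; i-Pr3SiOTf; acetylide oxidation to the ynolate and O-silylation).
   - Irradiation and heating of 11 with F2 as in step 14 should give 2-[(4-methoxybenzyloxy)methyl]-6-[(S)-1-(tert-butyldimethylsilyloxy)-3-methylbutyl]-3-(triisopropylsilyloxy)phenol F3 with the same regiochemistry.
   - MeI/Cs2CO3 gives its methyl ether F4, and K2CO3 in MeOH cleaves only the aryl silyl ether to 3-methoxy-2-[(4-methoxybenzyloxy)methyl]-4-[(S)-1-(tert-butyldimethylsilyloxy)-3-methylbutyl]phenol F5.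
   - Ring B is then attached by nucleophilic aromatic substitution. 2-Fluoro-5-methylphenol is protected as 1-fluoro-4-methyl-2-(SEM-oxy)benzene F6 (SEMCl, i-Pr2NEt), lithiated next to fluorine (n-BuLi, PMDTA, THF, −78 °C) and formylated with DMF to 2-fluoro-5-methyl-3-(SEM-oxy)benzaldehyde F7.
   - F5 and F7 with K2CO3 in DMF at 90 °C should give 2-{3-methoxy-2-[(4-methoxybenzyloxy)methyl]-4-[(S)-1-(tert-butyldimethylsilyloxy)-3-methylbutyl]phenoxy}-5-methyl-3-(SEM-oxy)benzaldehyde F8, whose acetalization under the conditions of step 11 gives 30.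

2. Step 12. Capture of the lithium aryloxyacetylide by slowly depolymerizing paraformaldehyde may be incomplete, ortho-lithiation next to the SEM-oxy group may set in on warming, and the propargylic alcohol may rearrange (Meyer–Schuster type) to an aryl acrylate on work-up or silica. The fallback sets out from 20 and comes back at 24: the carbinol carbon is brought in already etherified.
   - 4-Methoxybenzyl alcohol, NaH, ClCH2SMe and NaI give 4-methoxybenzyl (methylthio)methyl ether F9.
   - SO2Cl2 (CH2Cl2, −78 °C) converts it into 4-methoxybenzyl chloromethyl ether F10.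
   - Acetylide 22, generated from 20 as in step 12, is alkylated with F10 at −78 °C to give 24 directly, so neither formaldehyde nor the free alcohol 23 is involved.

3. Step 19. Fluoride-induced fragmentation of the phenolic SEM ether at the hindered ring B position may be sluggish, so that the carboxylate and benzylic alkoxide are exposed to hot basic fluoride for long times (incomplete deprotection or decomposition). The fallback sets out from 33 and comes back at 35: SEM is removed by acetal hydrolysis instead of fluoride fragmentation.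
   - Bu4NF in THF at 0 °C → rt removes only the TBS ether and gives 6-(ArB-oxy)-3-[(S)-1-hydroxy-3-methylbutyl]-2-methoxybenzoic acid F11.
   - 2 M aq HCl in THF at 40 °C then hydrolyses the SEM formaldehyde acetal and the dioxolane in one operation to 35. The medium is kept alcohol-free so that the benzylic alcohol cannot be etherified.

**Further compounds**

F1 | step 14 | 4-methoxybenzyl propargyl ether | COc1ccc(COCC#C)cc1
F2 | step 14 | triisopropyl({3-[(4-methoxybenzyl)oxy]prop-1-yn-1-yl}oxy)silane | COc1ccc(COCC#CO[Si](C(C)C)(C(C)C)C(C)C)cc1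
F3 | step 14 | 2-[(4-methoxybenzyloxy)methyl]-6-[(S)-1-(tert-butyldimethylsilyloxy)-3-methylbutyl]-3-(triisopropylsilyloxy)phenol | Oc1c([C@@H](O[Si](C)(C)C(C)(C)C)CC(C)C)ccc(O[Si](C(C)C)(C(C)C)C(C)C)c1COCc1ccc(OC)cc1
F4 | step 14 | methyl ether of F3 | COc1c([C@@H](O[Si](C)(C)C(C)(C)C)CC(C)C)ccc(O[Si](C(C)C)(C(C)C)C(C)C)c1COCc1ccc(OC)cc1
F5 | step 14 | 3-methoxy-2-[(4-methoxybenzyloxy)methyl]-4-[(S)-1-(tert-butyldimethylsilyloxy)-3-methylbutyl]phenol | COc1c([C@@H](O[Si](C)(C)C(C)(C)C)CC(C)C)ccc(O)c1COCc1ccc(OC)cc1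
F6 | step 14 | 1-fluoro-4-methyl-2-{[2-(trimethylsilyl)ethoxy]methoxy}benzene | Cc1ccc(F)c(OCOCC[Si](C)(C)C)c1
F7 | step 14 | 2-fluoro-5-methyl-3-{[2-(trimethylsilyl)ethoxy]methoxy}benzaldehyde | Cc1cc(C=O)c(F)c(OCOCC[Si](C)(C)C)c1
F8 | step 14 | 2-{3-methoxy-2-[(4-methoxybenzyloxy)methyl]-4-[(S)-1-(tert-butyldimethylsilyloxy)-3-methylbutyl]phenoxy}-5-methyl-3-{[2-(trimethylsilyl)ethoxy]methoxy}benzaldehyde | COc1c([C@@H](O[Si](C)(C)C(C)(C)C)CC(C)C)ccc(Oc2c(OCOCC[Si](C)(C)C)cc(C)cc2C=O)c1COCc1ccc(OC)cc1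
F9 | step 12 | 4-methoxybenzyl (methylthio)methyl ether | COc1ccc(COCSC)cc1
F10 | step 12 | 4-methoxybenzyl chloromethyl ether | COc1ccc(COCCl)cc1
F11 | step 19 | 6-(ArB-oxy)-3-[(S)-1-hydroxy-3-methylbutyl]-2-methoxybenzoic acid | COc1c([C@@H](O)CC(C)C)ccc(Oc2c(OCOCC[Si](C)(C)C)cc(C)cc2C3OCCO3)c1C(=O)O
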